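## Retrosynthetic overview

1. Target 26 ⇐ tert-butyl ester cleavage and C15 oxidation of β-keto lactone 24; ring C is closed last, by reductive Dieckmann cyclisation and C-methylation of spiro-butenolide 22.
2. 22 ⇐ dehydration and intramolecular Diels–Alder reaction of hydroxybutenolide triene 19: cyclohexene ring A and the 11-membered ring D form together and set C6, C9 and C11.
3. 19 ⇐ B-alkyl Suzuki coupling of alkene 13 with dienyl iodide 17; lactone ring B of 13 comes from a methyl ketone and glyoxylic acid.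
4. 13 ⇐ (S)-limonene: cyclic hydroboration sets Cb, Zr-catalysed carboalumination sets C2, nitrosative cleavage opens the menthane ring; Ca is the limonene stereocentre.
5. Ring order: B, then A + D in one operation, then C.

Labels (in target SMILES order): Me–C2, C3, C4, C5, C6 (ring-A CH), C7=C8(CO2H), C9 (ring-A CHMe), C10, C11 (spiro C–O), O1, C12 (lactone C=O), C13 (CMe), C14 and C15 (dione), Ca, C17 (CH2), C16 (fusion CH), Cb (CHMe), Cc (CH2). Ring A = cyclohexene, ring B = lactone, ring C = dione ring, ring D = 11-membered ring.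

Assumption: the thexylborane cyclic hydroboration of limonene gives the C8 epimer with the methyl group equatorial in the boracycle (the (8S)-diol from (S)-limonene), and the target's Ca configuration (substituent cis to C16–C11 on ring C) is the more stable one.

## Route

Step 1
Reactants: 1 (S)-(−)-limonene
Product: 3 (1S,2S,5S)-5-[(2S)-1-hydroxypropan-2-yl]-2-methylcyclohexan-1-ol, via cyclic thexylborane 2 (not isolated)
Conditions: thexylborane (from BH3·THF and 2,3-dimethylbut-2-ene), THF, 0 °C to rt; then NaOH, H2O2, 0 to 40 °C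
Reagents that add atoms: hydrogen peroxide, OO
Why: Brown cyclic hydroboration: boron adds to the isopropenyl terminus and then syn to the ring alkene from the side-chain face, the chair 2-borabicyclo[3.3.1]nonane with equatorial C8 methyl fixes Cb relative to Ca, and oxidation retains configuration.

Step 2
Reactants: 3 (1S,2S,5S)-5-[(2S)-1-hydroxypropan-2-yl]-2-methylcyclohexan-1-ol
Product: 4 (2S)-2-[(1S,3S,4S)-3-hydroxy-4-methylcyclohexyl]propyl 4-methylbenzenesulfonate
Conditions: TsCl (1.05 equiv), pyridine, CH2Cl2, 0 °C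
Reagents that add atoms: 4-toluenesulfonyl chloride, Cc1ccc(cc1)S(Cl)(=O)=O
Why: Selective sulfonylation of the primary over the hindered secondary hydroxyl; no stereocentre is touched.

Step 3
Reactants: 4 (2S)-2-[(1S,3S,4S)-3-hydroxy-4-methylcyclohexyl]propyl 4-methylbenzenesulfonate
Product: 5 (1S,2S,5S)-2-methyl-5-[(2R)-pent-4-en-2-yl]cyclohexan-1-ol
Conditions: CH2=CHMgBr (4 equiv), CuI (10 mol %), THF, −30 to 0 °C
Reagents that add atoms: vinylmagnesium bromide, C=C[Mg]Br
Why: Copper-catalysed Grignard substitution (Kochi type) at the primary tosylate; the alcohol is carried as its magnesium alkoxide.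

Step 4
Reactants: 5 (1S,2S,5S)-2-methyl-5-[(2R)-pent-4-en-2-yl]cyclohexan-1-ol
Product: 7 (1S,2S,5S)-2-methyl-5-[(2R,4R)-4-methylhept-6-en-2-yl]cyclohexan-1-ol, via bis(dimethylaluminium) species 6 (not isolated)
Conditions: Me3Al (4 equiv), (+)-bis(1-neomenthylindenyl)zirconium dichloride (5 mol %), methylaluminoxane, CH2Cl2, 0 to 23 °C; then Zn(OTf)2, DMF, 70 °C; CH2=CHBr, Pd(DPEphos)Cl2 (3 mol %), i-Bu2AlH (6 mol %), 23 °C
Reagents that add atoms: trimethylaluminium, C[Al](C)C; vinyl bromide, C=CBr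
Why: Negishi Zr-catalysed asymmetric carboalumination adds Me–Al across the terminal alkene under catalyst control to set C2 (syn to the Cb methyl), and the alkylalane is transmetalated to zinc and vinylated by Negishi coupling under zerovalent palladium catalysis.

Step 5
Reactants: 7 (1S,2S,5S)-2-methyl-5-[(2R,4R)-4-methylhept-6-en-2-yl]cyclohexan-1-ol
Product: 8 (2S,5S)-2-methyl-5-[(2R,4R)-4-methylhept-6-en-2-yl]cyclohexan-1-one
Conditions: Dess–Martin periodinane, NaHCO3, CH2Cl2, 0 °C to rt
Reagents that add atoms: none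
Why: Dess–Martin oxidation of the secondary alcohol; the terminal alkene is inert.

Step 6
Reactants: 8 (2S,5S)-2-methyl-5-[(2R,4R)-4-methylhept-6-en-2-yl]cyclohexan-1-one
Product: 10 ethyl (3S,4R,6R)-3-[3-(hydroxyimino)butyl]-4,6-dimethylnon-8-enoate, via 2-methyl-2-nitroso ketone 9 (not isolated)
Conditions: isopentyl nitrite (1.2 equiv), NaOEt (1.5 equiv), EtOH, 0 °C to rt; AcOH quench
Reagents that add atoms: isopentyl nitrite, CC(C)CCON=O; sodium ethoxide, CC[O-].[Na+]
Why: Nitrosative retro-Claisen cleavage: C-nitrosation at the methyl-bearing α-carbon gives a tertiary nitroso ketone that cannot tautomerise, and ethoxide attack on the carbonyl cleaves the ring to the ethyl ester (C14) and the oxime of the C11 methyl ketone.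

Step 7
Reactants: 10 ethyl (3S,4R,6R)-3-[3-(hydroxyimino)butyl]-4,6-dimethylnon-8-enoate; 11 glyoxylic acid (used as monohydrate)
Product: 13 ethyl (3S,4R,6R)-3-[(2-hydroxy-2-methyl-5-oxo-2,5-dihydrofuran-3-yl)methyl]-4,6-dimethylnon-8-enoate, via keto ester 12 (not isolated)
Conditions: 11 (6 equiv), 1,4-dioxane/H2O, 25 °C; then 85% H3PO4, 85 °C
Reagents that add atoms: none
Why: Trans-oximation to glyoxylic acid frees the methyl ketone, whose more substituted enol undergoes acid-catalysed aldol condensation with glyoxylic acid at C16, and the (Z)-4-oxo-enoic acid closes to the 5-hydroxybutenolide (ring B).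

Step 8
Reactants: 14 tert-butyl but-2-ynoate
Product: 15 tert-butyl (2E)-2-(tributylstannyl)but-2-enoate
Conditions: Bu3SnH (1.1 equiv), Pd(PPh3)4 (2 mol %), THF, 0 °C to rt
Reagents that add atoms: tributyltin hydride, CCCC[SnH](CCCC)CCCC
Why: Palladium-catalysed syn hydrostannation places tin α to the ester, so the methyl group is cis to the ester and trans to tin.

Step 9
Reactants: 15 tert-butyl (2E)-2-(tributylstannyl)but-2-enoate; 16 (E)-1,2-diiodoethene
Product: 17 tert-butyl (2Z,3E)-2-ethylidene-4-iodobut-3-enoate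
Conditions: 16 (3 equiv), Pd2(dba)3 (2.5 mol %), AsPh3 (10 mol %), CuI (10 mol %), DMF, rt
Reagents that add atoms: none
Why: Stille coupling with retention of both alkene geometries; excess diiodide suppresses double coupling.

Step 10
Reactants: 13 ethyl (3S,4R,6R)-3-[(2-hydroxy-2-methyl-5-oxo-2,5-dihydrofuran-3-yl)methyl]-4,6-dimethylnon-8-enoate; 17 tert-butyl (2Z,3E)-2-ethylidene-4-iodobut-3-enoate
Product: 19 1-tert-butyl 13-ethyl (2Z,3E,8R,10R,11S)-2-ethylidene-11-[(2-hydroxy-2-methyl-5-oxo-2,5-dihydrofuran-3-yl)methyl]-8,10-dimethyltridec-3-enedioate, via B-alkyl-9-BBN 18 (not isolated)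
Conditions: 9-BBN-H (2.5 equiv), THF, 0 °C to rt; then 17, Pd(dppf)Cl2 (5 mol %), AsPh3, Cs2CO3, DMF/H2O, rt; pH 3 work-up
Reagents that add atoms: none
Why: Anti-Markovnikov hydroboration of the terminal alkene followed by B-alkyl Suzuki–Miyaura coupling, which keeps the diene geometry and creates no stereocentre.

Step 11
Reactants: 19 1-tert-butyl 13-ethyl (2Z,3E,8R,10R,11S)-2-ethylidene-11-[(2-hydroxy-2-methyl-5-oxo-2,5-dihydrofuran-3-yl)methyl]-8,10-dimethyltridec-3-enedioate
Product: 22 spiro-butenolide macrocycle (rings A/B/D; tert-butyl ester; CH2CO2Et on Ca), via pseudoester trifluoroacetate 20 (not isolated), via methylenebutenolide triene 21 (not isolated)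
Conditions: (CF3CO)2O, Et3N, CH2Cl2, −20 °C; NaHCO3 wash; then toluene (1 mM), 2,6-di-tert-butyl-4-methylphenol, 110 °C
Reagents that add atoms: none
Why: Intramolecular Diels–Alder reaction of the 5-methylenebutenolide unveiled in situ (reacting at its exocyclic alkene): the diene, with C5 and the C9 methyl both outside, adds through the lactone-oxygen-endo, tether-exo transition state (C5 and C9-Me cis to O1, trans ring fusion at C6–C11), and the π-face is the one that leaves the CH2CO2Et branch on Ca outside the forming 11-membered ring.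

Step 12
Reactants: 22 spiro-butenolide macrocycle (rings A/B/D; tert-butyl ester; CH2CO2Et on Ca)
Product: 24 tetracyclic β-keto lactone tert-butyl ester (15-deoxo target ester), via lithium enolate 23 (not isolated)
Conditions: LiBH(s-Bu)3 (1.2 equiv), THF, −78 to 0 °C; then MeI, DMPU, 0 °C to rt
Reagents that add atoms: iodomethane, CI
Why: Reductive Dieckmann cyclisation: conjugate hydride addition at C16 anti to the macrocycle gives the lactone enolate regiospecifically, it acylates on the ester arm held on the upper face to close ring C cis-fused, and the resulting β-keto lactone enolate is C-methylated on the only open face to fix C13.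

Step 13
Reactants: 24 tetracyclic β-keto lactone tert-butyl ester (15-deoxo target ester)
Product: 25 tert-butyl ester of the target
Conditions: SeO2 (1.5 equiv), 1,4-dioxane/H2O (30:1), 90 °C
Reagents that add atoms: selenium dioxide, O=[Se]=O
Why: Riley oxidation of the only enolisable α-methylene (C15; C13 is quaternary) gives the 1,2-dione, and Ca keeps its more stable configuration.

Step 14
Reactants: 25 tert-butyl ester of the target
Product: 26 CNP0115928.1
Conditions: CF3CO2H/CH2Cl2 (1:4), 0 °C to rt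
Reagents that add atoms: none
Why: Acidolysis of the tert-butyl ester (loss of isobutene) under conditions that leave the lactone, the dione and all stereocentres untouched.

## Compound list

1 | (S)-(−)-limonene | CC1=CC[C@H](CC1)C(C)=C | starting material
2 | 2-(2,3-dimethylbutan-2-yl)-4,8-dimethyl-2-borabicyclo[3.3.1]nonane (boron bonded to C9 and C2 of the p-menthane skeleton) | C[C@@H]1[C@@H]2C[C@H](CC1)[C@H](C)CB2C(C)(C)C(C)C | intermediate
3 | (1S,2S,5S)-5-[(2S)-1-hydroxypropan-2-yl]-2-methylcyclohexan-1-ol | C[C@@H]1[C@@H](O)C[C@H](CC1)[C@H](C)CO | intermediate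
4 | (2S)-2-[(1S,3S,4S)-3-hydroxy-4-methylcyclohexyl]propyl 4-methylbenzenesulfonate | C[C@@H]1[C@@H](O)C[C@H](CC1)[C@H](C)COS(=O)(=O)c1ccc(C)cc1 | intermediate
5 | (1S,2S,5S)-2-methyl-5-[(2R)-pent-4-en-2-yl]cyclohexan-1-ol | C[C@@H]1[C@@H](O)C[C@H](CC1)[C@H](C)CC=C | intermediate
6 | O-dimethylaluminium alkoxide of 5 carrying the (2S)-2-methyl-3-(dimethylaluminio)propyl terminus | C[C@@H]1[C@@H](O[Al](C)C)C[C@H](CC1)[C@H](C)C[C@H](C)C[Al](C)C | intermediate
7 | (1S,2S,5S)-2-methyl-5-[(2R,4R)-4-methylhept-6-en-2-yl]cyclohexan-1-ol | C[C@@H]1[C@@H](O)C[C@H](CC1)[C@H](C)C[C@H](C)CC=C | intermediate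
8 | (2S,5S)-2-methyl-5-[(2R,4R)-4-methylhept-6-en-2-yl]cyclohexan-1-one | C[C@@H]1C(=O)C[C@H](CC1)[C@H](C)C[C@H](C)CC=C | intermediate
9 | (5S)-2-methyl-5-[(2R,4R)-4-methylhept-6-en-2-yl]-2-nitrosocyclohexan-1-one (C2 epimers) | CC1(N=O)C(=O)C[C@H](CC1)[C@H](C)C[C@H](C)CC=C | intermediate
10 | ethyl (3S,4R,6R)-3-[3-(hydroxyimino)butyl]-4,6-dimethylnon-8-enoate (oxime E/Z mixture) | CCOC(=O)C[C@H](CCC(C)=NO)[C@H](C)C[C@H](C)CC=C | intermediate
11 | glyoxylic acid (used as monohydrate) | O=CC(=O)O | starting material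
12 | ethyl (3S,4R,6R)-4,6-dimethyl-3-(3-oxobutyl)non-8-enoate | CCOC(=O)C[C@H](CCC(C)=O)[C@H](C)C[C@H](C)CC=C | intermediate
13 | ethyl (3S,4R,6R)-3-[(2-hydroxy-2-methyl-5-oxo-2,5-dihydrofuran-3-yl)methyl]-4,6-dimethylnon-8-enoate (hemiketal carbon as epimer mixture) | CCOC(=O)C[C@H](CC1=CC(=O)OC1(C)O)[C@H](C)C[C@H](C)CC=C | intermediate
14 | tert-butyl but-2-ynoate | CC#CC(=O)OC(C)(C)C | starting material
15 | tert-butyl (2E)-2-(tributylstannyl)but-2-enoate | C/C=C(/[Sn](CCCC)(CCCC)CCCC)C(=O)OC(C)(C)C | intermediate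
16 | (E)-1,2-diiodoethene | I/C=C/I | starting material
17 | tert-butyl (2Z,3E)-2-ethylidene-4-iodobut-3-enoate | C/C=C(/C=C/I)C(=O)OC(C)(C)C | intermediate
18 | B-alkyl-9-borabicyclo[3.3.1]nonane from 13 (boron on the former terminal carbon C5) | CCOC(=O)C[C@H](CC1=CC(=O)OC1(C)O)[C@H](C)C[C@H](C)CCCB1C2CCCC1CCC2 | intermediate
19 | 1-tert-butyl 13-ethyl (2Z,3E,8R,10R,11S)-2-ethylidene-11-[(2-hydroxy-2-methyl-5-oxo-2,5-dihydrofuran-3-yl)methyl]-8,10-dimethyltridec-3-enedioate | CCOC(=O)C[C@H](CC1=CC(=O)OC1(C)O)[C@H](C)C[C@H](C)CCC/C=C/C(=C/C)C(=O)OC(C)(C)C | intermediate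
20 | O-trifluoroacetate of the hemiketal hydroxyl of 19 | CCOC(=O)C[C@H](CC1=CC(=O)OC1(C)OC(=O)C(F)(F)F)[C@H](C)C[C@H](C)CCC/C=C/C(=C/C)C(=O)OC(C)(C)C | intermediate
21 | 1-tert-butyl 13-ethyl (2Z,3E,8R,10R,11S)-2-ethylidene-8,10-dimethyl-11-[(2-methylidene-5-oxo-2,5-dihydrofuran-3-yl)methyl]tridec-3-enedioate | CCOC(=O)C[C@H](CC1=CC(=O)OC1=C)[C@H](C)C[C@H](C)CCC/C=C/C(=C/C)C(=O)OC(C)(C)C | intermediate
22 | Diels–Alder adduct: ring A (tert-butyl cyclohexenecarboxylate) spiro-fused at C11 to the 2(5H)-furanone ring B; 11-membered ring D from C6 to C16; ethoxycarbonylmethyl on Ca; C2, C6, C9, C11, Ca, Cb as in the target | C[C@@H]1CCC[C@H]2C=C(C(=O)OC(C)(C)C)[C@@H](C)C[C@@]23OC(=O)C=C3C[C@@H](CC(=O)OCC)[C@H](C)C1 | intermediate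
23 | lithium enolate (C13=C14–O−) of the ring-C-closed β-keto lactone | C[C@@H]1CCC[C@H]2C=C(C(=O)OC(C)(C)C)[C@@H](C)C[C@@]23OC(=O)C2=C([O-])C[C@H](C[C@H]23)[C@H](C)C1.[Li+] | intermediate
24 | tert-butyl ester of 15-deoxo-26 (rings A–D; C14 ketone, C15 methylene; all eight stereocentres as in the target) | C[C@@H]1CCC[C@H]2C=C(C(=O)OC(C)(C)C)[C@@H](C)C[C@@]23OC(=O)[C@@]2(C)C(=O)C[C@H](C[C@H]23)[C@H](C)C1 | intermediate
25 | tert-butyl ester of 26 | C[C@@H]1CCC[C@H]2C=C(C(=O)OC(C)(C)C)[C@@H](C)C[C@@]23OC(=O)[C@@]2(C)C(=O)C(=O)[C@H](C[C@H]23)[C@H](C)C1 | intermediate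
26 | CNP0115928.1 | C[C@@H]1CCC[C@H]2C=C(C(=O)O)[C@@H](C)C[C@@]23OC(=O)[C@@]2(C)C(=O)C(=O)[C@H](C[C@H]23)[C@H](C)C1 | target

## Step count and risks

Total step count: 14. Longest linear sequence: 12 (steps 1–7 and 10–14); steps 8–9 make the dienyl iodide.

Step 11 is the most likely to fail: the π-face is controlled only by Ca and the chain, and 21 can dimerise. The fallback sets out from 13 and comes back at 24 by building ring C before the cycloaddition. Compound 13 is converted into its methyl pseudoester, ethyl (3S,4R,6R)-3-[(2-methoxy-2-methyl-5-oxo-2,5-dihydrofuran-3-yl)methyl]-4,6-dimethylnon-8-enoate F4 (MeOH, pyridinium p-toluenesulfonate). C16 is then set by ligand-controlled copper hydride conjugate reduction (Cu(OAc)2, (S)-DTBM-SEGPHOS, polymethylhydrosiloxane), ring C is closed by Dieckmann cyclisation of the lactone enolate (LiN(SiMe3)2) and the product is C-methylated (MeI) to the bicyclic methoxy keto lactone F5. The diene is attached as in step 10 to give the triene methoxy lactone F6, methanol is eliminated (Me3SiOTf, i-Pr2NEt) to the bicyclic 5-methylene lactone F7, and heating F7 (toluene, 110 °C) lets the cis-fused B/C bicycle differentiate the dienophile faces, so the intramolecular Diels–Alder reaction gives 24 directly.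

Step 12 is the second risk: hydride delivery to the hindered β-carbon beside the spiro centre may lose to 1,2-reduction. The fallback sets out from 22 and comes back at 24 by separating reduction from ring closure. The butenolide alkene is reduced with [(Ph3P)CuH]6 in toluene to the saturated spiro-lactone diester F8; LiN(SiMe3)2 (2.2 equiv) then removes the more acidic lactone α-proton, the Dieckmann product is held as its stabilised enolate, and MeI gives 24.

Step 1 is the third risk: the C8 selectivity of the cyclic hydroboration may be low. The fallback sets out from 1 and comes back at 3 by replacing reagent control with separation of epimers. Only the isopropenyl group is hydroborated (9-BBN-H; NaOH, H2O2) to give (4S)-p-menth-1-en-9-ol F1 as C8 epimers. Esterification with 3,5-dinitrobenzoyl chloride and fractional crystallisation gives (4S,8S)-p-menth-1-en-9-yl 3,5-dinitrobenzoate F2, and saponification (K2CO3, MeOH) gives (4S,8S)-p-menth-1-en-9-ol F3. Thexylborane then converts F3 into an alkoxyborane that hydroborates the ring alkene intramolecularly from the side-chain face, and oxidation (NaOH, H2O2) returns 3.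

Further compounds
F1 | step 1 | (4S)-p-menth-1-en-9-ol (C8 epimer mixture) | CC1=CC[C@H](CC1)C(C)CO
F2 | step 1 | (4S,8S)-p-menth-1-en-9-yl 3,5-dinitrobenzoate | CC1=CC[C@H](CC1)[C@H](C)COC(=O)c1cc(cc(c1)[N+]([O-])=O)[N+]([O-])=O
F3 | step 1 | (4S,8S)-p-menth-1-en-9-ol | CC1=CC[C@H](CC1)[C@H](C)CO
F4 | step 11 | ethyl (3S,4R,6R)-3-[(2-methoxy-2-methyl-5-oxo-2,5-dihydrofuran-3-yl)methyl]-4,6-dimethylnon-8-enoate | CCOC(=O)C[C@H](CC1=CC(=O)OC1(C)OC)[C@H](C)C[C@H](C)CC=C
F5 | step 11 | cis-fused B/C methoxy keto lactone (C11 bearing OMe and Me; C13 methylated; Ca carrying the (2R,4R)-4-methylhept-6-en-2-yl chain) | COC1(C)OC(=O)[C@@]2(C)C(=O)C[C@H](C[C@@H]12)[C@H](C)C[C@H](C)CC=C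
F6 | step 11 | F5 extended to the tert-butyl (2Z,3E)-2-ethylidene-dienoate | COC1(C)OC(=O)[C@@]2(C)C(=O)C[C@H](C[C@@H]12)[C@H](C)C[C@H](C)CCC/C=C/C(=C/C)C(=O)OC(C)(C)C
F7 | step 11 | cis-fused B/C 5-methylene lactone triene (enol lactone dienophile) | C=C1OC(=O)[C@@]2(C)C(=O)C[C@H](C[C@@H]12)[C@H](C)C[C@H](C)CCC/C=C/C(=C/C)C(=O)OC(C)(C)C
F8 | step 12 | 13,16-dihydro-22 (saturated spiro-lactone; C16–H set; CH2CO2Et on Ca) | C[C@@H]1CCC[C@H]2C=C(C(=O)OC(C)(C)C)[C@@H](C)C[C@@]23OC(=O)C[C@H]3C[C@@H](CC(=O)OCC)[C@H](C)C1
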